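The data are simulated on assumed constants, noise included.

- Judge this flask by cQ in molar and leave percent of D aside.

| setting | delta | alpha | theta | flask |
|---|---|---|---|---|
| D | 0.20 M | 0.20 M | 0.10 M | 0.20 M |
| L | 0.20 M | 0.20 M | 0.20 M | 0.200 M |
| G | 0.040 M | 0.090 M | 0.060 M | 0.0600 M |
| remark | run made earlier | run made earlier | run made earlier |  |
| time |  |  |  | 50 h |

| run | time / h | D / % | Q / % | X / % |
|---|---|---|---|---|
| delta | 8.00 | 69.3 | 11.9 | 0.3 |
| delta | 15.0 | 49.3 | 22.5 | 0.5 |
| delta | 25.0 | 27.2 | 34.3 | 2.1 |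
| delta | 30.0 | 18.1 | 39.0 | 3.6 |
| alpha | 2.50 | 83.7 | 2.5 | 0 |
| alpha | 6.00 | 66.1 | 8.3 | 0 |
| alpha | 12.0 | 43.9 | 17.5 | 1.3 |
| alpha | 30.0 | 2.0 | 38.6 | 4.0 |
| theta | 2.50 | 79.9 | 4.9 | 0 |
| theta | 6.00 | 55.7 | 16.4 | 0 |
| theta | 12.0 | 21.9 | 35.8 | 0.8 |
| theta | 30.0 | 0 | 66.0 | 3.3 |

(standard deviation of a reading: 0.3 percentage points)

- percent here means D units held: one X counts as two
- D is a solid; its amount is given per volume of the solution
- the analysis behind the earlier runs scatters by 0.3 percentage points, standard deviation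
- at the start none of D is in solution
- as a choice and as an amount asked, D means what is still solid

1. the species in which most of what was charged as D, at 50 h sits (Q / D / X)
2. the largest share itself, whichever of these holds it, in percent of the D charged

- The puzzle: at 30.0 h, alpha with G 0.090 M holds D 2.0% where delta with G 0.040 M holds 18.1%, yet Q reads 38.6% in alpha and 39.0% in delta.
- As cQ, delta stands at 0.0780 M and alpha at 0.0772 M, while theta, with half the D, reaches 0.0660 M; so from delta to alpha, where the charge of G is the setting that differs, D moves while cQ barely stirs.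
- Delta's last reading gives 0.0165 h⁻¹: the L clock, the apparent first-order constant at which cQ climbs towards the L charge.
- Run to 50 h, this reckoning gives cQ 0.112 M, which is 56.1% of the D charged.
- The forecast says Q at 52%, lower than this reckoning, and it expects X “perhaps taking some Q”.

- The flask gives Q at 52.8%, as forecast, so cQ is 0.106 M and its L clock reads 0.0150 h⁻¹.

    L ⇌ Z (K = 3.33, k = 0.00152 min⁻¹)
    D + G → J (k = 0.00876 M⁻¹ min⁻¹)
    E + L → Q (k = 0.0367 M⁻¹ min⁻¹)
    2 E → X (k = 0.00253 M⁻¹ min⁻¹)
    D ⇌ E, rate k5*(cs5 - [E]) while solid is left; crystals form when [E] > cs5 (solubility = 0.120 M, k = 7.85 × 10⁻⁴ min⁻¹)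

- Half the turnover of L into Z up to the asked time was done by 2.59 h and half that of E + L into Q by 18.1 h, while solid D fell to 50.5% at 12.5 h and 0% at 37.5 h. The neighbour flask with 0.80 M of D keeps most in D, at 68.2%, and its Q of 13.8% is cQ 0.110 M, an L clock of 0.0161 h⁻¹.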